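**Plan**

1. Numbering (eremophilane): ring A is C1–C5 and C10 (C2 ketone, methyls on C4 and C5); ring B is C5–C10 (isopropenyl on C7, esters on C8 and C9). The retrosynthesis cuts the two ester C–O bonds, then C4–H and C9–H (enone and ketone reductions), then C5–C10 and C1–C2 together, then the chain bonds C9–C10, C5–C6, C3–C4 and C7–C8.
2. Enabling feature: the cis C5–C10 fusion bond lies next to the C9 oxygen and ring A carries its oxygen on C2. Rings A and B therefore map onto a C1=C10 vinyl ketone (C9=O) tethered through C8–C7–C6 to an E,E 1-alkoxy diene C2=C3–C4=C5.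
3. Forward: an Evans aldol joins C7–C8; a Suzuki coupling (C3–C4) and a Negishi coupling (C5–C6) attach the diene; a vinyl Grignard reagent (C9–C10) completes the trienone; both rings then close in one cycloaddition.
4. Stereochemistry: the auxiliary sets C7 and C8; a chelate between C9=O and the C8 benzyloxy group, plus the endo mode, relays them to C10 and C5. C9 comes from a hindered hydride, C4 from axial protonation of the enone, and the side-chain centre from (R)-2-methylbutanoic acid.
5. The C2 oxygen is carried as an ethyl enol ether and later unmasked oxidatively to the enone; O8 carries a benzyl group that is removed in the enone reduction.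

Key step: step 11

Remark: bicyclic compounds are named with the eremophilane numbers defined above, and the descriptors refer to that numbering.

**Step 1**
Reactants: 1 (R)-4-benzyl-1,3-oxazolidin-2-one; 2 3-methylbut-3-enoic acid
Product: 4 (4R)-4-benzyl-3-(3-methylbut-3-enoyl)-1,3-oxazolidin-2-one, via mixed pivalic anhydride 3 (not isolated)
Conditions: 2, t-BuCOCl, Et3N, THF, −78 → 0 °C; then 1 pre-treated with n-BuLi (THF, −78 °C), −78 → 0 °C
Reagents that add atoms: 3-methylbut-3-enoic acid (2), C=C(C)CC(=O)O
Why: N-acylation of the lithiated oxazolidinone by a mixed pivalic anhydride is the standard entry to such imides, and the low temperature keeps the β,γ-double bond out of conjugation.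

**Step 2**
Reactants: 4 (4R)-4-benzyl-3-(3-methylbut-3-enoyl)-1,3-oxazolidin-2-one; 5 ethyl glyoxylate
Product: 7 ethyl (2R,3R)-3-[(4R)-4-benzyl-2-oxo-1,3-oxazolidine-3-carbonyl]-2-hydroxy-4-methylpent-4-enoate, via boron enolate 6 (not isolated)
Conditions: Bu2BOTf, Et3N, CH2Cl2, −78 → 0 °C; then freshly distilled 5, −78 → 0 °C; pH 7 buffer, MeOH, H2O2, 0 °C
Reagents that add atoms: ethyl glyoxylate (5), CCOC(=O)C=O
Why: Evans syn-aldol reaction: the Z boron enolate reacts through a closed chair transition state on the face away from the auxiliary benzyl group, which sets C7 and C8 (2R,3R in 7) in one operation with the strongly electrophilic glyoxylate as acceptor.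

**Step 3**
Reactants: 7 aldol adduct; 8 2-benzyloxy-1-methylpyridinium triflate
Product: 9 ethyl (2R,3R)-2-(benzyloxy)-3-[(4R)-4-benzyl-2-oxo-1,3-oxazolidine-3-carbonyl]-4-methylpent-4-enoate
Conditions: 8, MgO, PhCF3, 85 °C
Reagents that add atoms: 2-benzyloxy-1-methylpyridinium triflate (8), C[n+]1ccccc1OCc1ccccc1.[O-]S(=O)(=O)C(F)(F)F
Why: Benzyl transfer from the pyridinium salt under neutral conditions (O-benzylation of an alcohol) avoids the retro-aldol and alkene-migration pathways open under basic or strongly acidic benzylation.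

**Step 4**
Reactants: 9 benzyl ether imide
Product: 11 (3R,4S)-3-(benzyloxy)-4-(prop-1-en-2-yl)oxolan-2-one, via hydroxy ester 10 (not isolated)
Conditions: LiBH4 (1.1 equiv), MeOH (1 equiv), THF, −10 → 0 °C; aq. NH4Cl; then PPTS (cat.), CH2Cl2, rt
Reagents that add atoms: none
Why: Reductive removal of the auxiliary: borohydride should attack the activated exocyclic imide carbonyl faster than the ester at low temperature, and the resulting γ-hydroxy ester closes to the five-membered lactone (lactonisation) with both stereocentres untouched.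

**Step 5**
Reactants: 11 lactone; 12 N,O-dimethylhydroxylamine hydrochloride
Product: 13 (2R,3S)-2-(benzyloxy)-3-(hydroxymethyl)-N-methoxy-N,4-dimethylpent-4-enamide
Conditions: 12, Me3Al, CH2Cl2, 0 °C → rt; aq. potassium sodium tartrate; crude product used at once
Reagents that add atoms: N,O-dimethylhydroxylamine hydrochloride (12), CNOC.Cl
Why: Aminolysis of a lactone with the aluminium amide of N,O-dimethylhydroxylamine (Weinreb amide formation) opens the ring at the acyl carbon and frees the C6 hydroxyl, which is iodinated immediately because the hydroxy amide can relactonise.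

**Step 6**
Reactants: 13 hydroxy amide; 14 iodine
Product: 15 (2R,3R)-2-(benzyloxy)-3-(iodomethyl)-N-methoxy-N,4-dimethylpent-4-enamide
Conditions: I2, PPh3, imidazole, CH2Cl2, 0 °C, dark
Reagents that add atoms: iodine (14), II
Why: Appel-type iodination of a primary alcohol proceeds by SN2 displacement of the alkoxyphosphonium ion and does not touch the stereocentres.

**Step 7**
Reactants: 16 but-2-yne; 14 iodine
Product: 17 (E)-2,3-diiodobut-2-ene
Conditions: I2, neutral Al2O3, hexane, rt, dark
Reagents that add atoms: iodine (14), II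
Why: Electrophilic iodination of an alkyne goes through an iodonium ion opened anti by iodide, giving the E-diiodide that fixes the trans relation of C3 and C6 across the future C4=C5 bond.

**Step 8**
Reactants: 17 (E)-2,3-diiodobut-2-ene; 18 (E)-2-(2-ethoxyvinyl)-4,4,5,5-tetramethyl-1,3,2-dioxaborolane
Product: 19 (1E,3E)-1-ethoxy-4-iodo-3-methylpenta-1,3-diene
Conditions: 17 (3 equiv), 18 (1 equiv), Pd(OAc)2 (3 mol%), SPhos (6 mol%), K3PO4, THF/H2O 10:1, 40 °C; chromatography on Et3N-treated silica
Reagents that add atoms: (E)-2-(2-ethoxyvinyl)-4,4,5,5-tetramethyl-1,3,2-dioxaborolane (18), CCO/C=C/B1OC(C)(C)C(C)(C)O1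
Why: Suzuki–Miyaura coupling proceeds with retention at both sp2 carbons, and an excess of the symmetrical diiodide together with the lower reactivity of the electron-rich product towards zerovalent palladium should limit the reaction to one C–I bond.

**Step 9**
Reactants: 15 iodide; 19 iodo-diene
Product: 21 (2R,3R,5E,7E)-2-(benzyloxy)-8-ethoxy-N-methoxy-N,5,6-trimethyl-3-(prop-1-en-2-yl)octa-5,7-dienamide, via alkylzinc iodide 20 (not isolated)
Conditions: Zn dust (activated with BrCH2CH2Br and Me3SiCl), LiCl, THF, 25 °C; then 19 (1.2 equiv), Pd(OAc)2 (3 mol%), SPhos (6 mol%), 25 → 40 °C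
Reagents that add atoms: (1E,3E)-1-ethoxy-4-iodo-3-methylpenta-1,3-diene (19), CCO/C=C/C(C)=C(C)/I
Why: Negishi coupling: zinc inserts into the primary C–I bond without disturbing the amide, and palladium-catalysed sp3–sp2 coupling with the alkenyl iodide forms C5–C6 with retention of the E,E-diene geometry.

**Step 10**
Reactants: 21 Weinreb amide; 22 vinylmagnesium bromide
Product: 23 (4R,5R,7E,9E)-4-(benzyloxy)-10-ethoxy-7,8-dimethyl-5-(prop-1-en-2-yl)deca-1,7,9-trien-3-one
Conditions: CH2=CHMgBr (2.5 equiv), THF, −78 → −20 °C; inverse quench into cold aq. NH4Cl; used directly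
Reagents that add atoms: vinylmagnesium bromide (22), C=C[Mg]Br
Why: Weinreb ketone synthesis: the magnesium-chelated tetrahedral adduct survives until the quench, so a single vinyl group is delivered and the α-benzyloxy stereocentre is not enolised.

**Step 11**
Reactants: 23 trienone
Product: 24 (2R,5S,7R,8R,10S)-8-(benzyloxy)-2-ethoxyeremophila-3,11-dien-9-one
Conditions: Me2AlCl (2.5 equiv), CH2Cl2, −78 → −30 °C; aq. NaHCO3 / potassium sodium tartrate
Reagents that add atoms: none
Why: Intramolecular Diels–Alder reaction of a 1,7,9-decatrien-3-one: the Lewis-acid-bound C1=C10 enone adds across the E,E C2=C3–C4=C5 ethoxy diene in a concerted but asynchronous [4+2] process that forms C5–C10 and C1–C2, the closest known reaction type being the Lewis-acid-promoted cyclisation of 1,7,9-decatrien-3-ones to cis-fused 1-octalones. Ring A closes as the new cyclohexene of the cycloaddition and ring B as the six-membered ring spanned by the C6–C9 tether, which also fixes the regiochemistry. C10 is controlled by C8: a five-membered chelate of the dimethylaluminium cation between C9=O and the C8 benzyloxy oxygen holds the enone s-cis and coplanar with the C8–O bond, so the diene, delivered through C7, can only reach the enone face that places H10 syn to H8. C5 is controlled by the endo mode, in which the C9 carbonyl lies under the diene while C6 occupies the outside (E) position of the diene terminus; this gives the cis ring fusion through a chair-like tether with the C7 isopropenyl group equatorial, and the E enol ether places the C2 ethoxy group trans to the C5 methyl, a centre erased later. The step needs endo over exo selectivity and a single enone face; the chelate, the Lewis acid and the matched equatorial C7 substituent should secure both, and the cis-fused ketone is also the more stable C10 epimer, so enolisation should not erode it. The fully substituted diene terminus is the demanding element and is the reason for Lewis-acid activation.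

**Step 12**
Reactants: 24 cis-fused ketone
Product: 25 (2R,5S,7R,8R,9S,10S)-8-(benzyloxy)-2-ethoxyeremophila-3,11-dien-9-ol
Conditions: LiBH(s-Bu)3, THF, −78 °C; then NaOH, H2O2, 0 °C
Reagents that add atoms: none
Why: Reduction with a bulky trialkylborohydride: ring B is a chair with the C7 and C8 substituents equatorial and the axial C5–C4 bond covering the lower face of C9, so hydride should enter along the equatorial direction and give the axial C9 alcohol cis to the C8 benzyloxy group (9S).

**Step 13**
Reactants: 25 allylic ethyl ether; 26 water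
Product: 27 (5S,7R,8R,9S,10S)-8-(benzyloxy)-9-hydroxyeremophila-3,11-dien-2-one
Conditions: DDQ (2 equiv), CH2Cl2/H2O 10:1, 0 °C → rt
Reagents that add atoms: water (26), O
Why: Oxidative cleavage of an allylic ether with DDQ: hydride abstraction from the allylic, oxygen-bearing C2–H gives an oxocarbenium ion that water converts through the hemiketal into the C2 enone, as with prenyl-type ethers, while the benzyl ether reacts far more slowly.

**Step 14**
Reactants: 27 enone
Product: 28 (4S,5R,7R,8R,9S,10S)-8,9-dihydroxyeremophil-11-en-2-one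
Conditions: Li (8 equiv), NH3(l)/THF, −78 °C, 30 min; isoprene, then NH4Cl
Reagents that add atoms: none
Why: Dissolving-metal reduction: the enone dianion is protonated at C4 along the axial direction from the face that carries the C9 hydroxyl, anti to the C5 methyl, which leaves the C4 methyl equatorial and cis to the C5 methyl (4S), and the enolate so formed is inert while the benzyl ether is cleaved reductively.

**Step 15**
Reactants: 28 diol ketone; 29 (R)-2-methylbutanoic acid
Product: 30 (4S,5R,7R,8R,9S,10S)-9-hydroxy-8-[(2R)-2-methylbutanoyloxy]eremophil-11-en-2-one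
Conditions: 29 (1.2 equiv), EDC·HCl, DMAP (0.2 equiv), CH2Cl2, −20 → 0 °C
Reagents that add atoms: (R)-2-methylbutanoic acid (29), CC[C@@H](C)C(=O)O
Why: Steglich esterification: the equatorial C8 hydroxyl is much more accessible than the axial C9 hydroxyl, which is flanked by the ring fusion and shielded by ring A, so one acyl group should enter at O8, and the α-alkyl acid is not prone to racemisation under carbodiimide activation.

**Step 16**
Reactants: 30 mono-ester; 31 tiglic acid
Product: 33 CNP0312791.1 = (4S,5R,7R,8R,9S,10S)-8-[(2R)-2-methylbutanoyloxy]-9-[(2E)-2-methylbut-2-enoyloxy]eremophil-11-en-2-one, via mixed tiglic anhydride 32 (not isolated)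
Conditions: 31, 2,4,6-Cl3C6H2COCl, Et3N, toluene, rt; then 30, DMAP, toluene, 60 °C
Reagents that add atoms: tiglic acid (31), C/C=C(\C)C(=O)O
Why: Yamaguchi esterification: the mixed trichlorobenzoic anhydride with DMAP acylates the hindered axial C9 hydroxyl, and the E geometry of the tiglate, the stable isomer, is retained.

**Compound list**

1 | (R)-4-benzyl-1,3-oxazolidin-2-one | O=C1N[C@H](Cc2ccccc2)CO1 | starting material
2 | 3-methylbut-3-enoic acid | C=C(C)CC(=O)O | starting material
3 | 3-methylbut-3-enoic pivalic anhydride | C=C(C)CC(=O)OC(=O)C(C)(C)C | intermediate (not isolated)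
4 | (4R)-4-benzyl-3-(3-methylbut-3-enoyl)-1,3-oxazolidin-2-one | C=C(C)CC(=O)N1[C@H](Cc2ccccc2)COC1=O | intermediate
5 | ethyl glyoxylate | CCOC(=O)C=O | starting material
6 | dibutylboron Z-enolate of imide 4 | CCCCB(CCCC)O/C(=C\C(C)=C)N1[C@H](Cc2ccccc2)COC1=O | intermediate (not isolated)
7 | ethyl (2R,3R)-3-[(4R)-4-benzyl-2-oxo-1,3-oxazolidine-3-carbonyl]-2-hydroxy-4-methylpent-4-enoate | CCOC(=O)[C@H](O)[C@@H](C(C)=C)C(=O)N1[C@H](Cc2ccccc2)COC1=O | intermediate
8 | 2-benzyloxy-1-methylpyridinium triflate | C[n+]1ccccc1OCc1ccccc1.[O-]S(=O)(=O)C(F)(F)F | starting material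
9 | ethyl (2R,3R)-2-(benzyloxy)-3-[(4R)-4-benzyl-2-oxo-1,3-oxazolidine-3-carbonyl]-4-methylpent-4-enoate | CCOC(=O)[C@H](OCc1ccccc1)[C@@H](C(C)=C)C(=O)N1[C@H](Cc2ccccc2)COC1=O | intermediate
10 | ethyl (2R,3S)-2-(benzyloxy)-3-(hydroxymethyl)-4-methylpent-4-enoate | CCOC(=O)[C@H](OCc1ccccc1)[C@@H](C(C)=C)CO | intermediate (not isolated)
11 | (3R,4S)-3-(benzyloxy)-4-(prop-1-en-2-yl)oxolan-2-one | O=C1OC[C@H](C(C)=C)[C@H]1OCc1ccccc1 | intermediate
12 | N,O-dimethylhydroxylamine hydrochloride | CNOC.Cl | starting material
13 | (2R,3S)-2-(benzyloxy)-3-(hydroxymethyl)-N-methoxy-N,4-dimethylpent-4-enamide | CON(C)C(=O)[C@H](OCc1ccccc1)[C@@H](C(C)=C)CO | intermediate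
14 | iodine | II | starting material
15 | (2R,3R)-2-(benzyloxy)-3-(iodomethyl)-N-methoxy-N,4-dimethylpent-4-enamide | CON(C)C(=O)[C@H](OCc1ccccc1)[C@@H](C(C)=C)CI | intermediate
16 | but-2-yne | CC#CC | starting material
17 | (E)-2,3-diiodobut-2-ene | I/C(C)=C(C)/I | intermediate
18 | (E)-2-(2-ethoxyvinyl)-4,4,5,5-tetramethyl-1,3,2-dioxaborolane | CCO/C=C/B1OC(C)(C)C(C)(C)O1 | starting material
19 | (1E,3E)-1-ethoxy-4-iodo-3-methylpenta-1,3-diene | CCO/C=C/C(C)=C(C)/I | intermediate
20 | [(2R,3R)-3-(benzyloxy)-4-[methoxy(methyl)amino]-4-oxo-2-(prop-1-en-2-yl)butyl]zinc iodide | CON(C)C(=O)[C@H](OCc1ccccc1)[C@@H](C(C)=C)C[Zn]I | intermediate (not isolated)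
21 | (2R,3R,5E,7E)-2-(benzyloxy)-8-ethoxy-N-methoxy-N,5,6-trimethyl-3-(prop-1-en-2-yl)octa-5,7-dienamide | CON(C)C(=O)[C@H](OCc1ccccc1)[C@@H](C(C)=C)C/C(C)=C(C)/C=C/OCC | intermediate
22 | vinylmagnesium bromide | C=C[Mg]Br | starting material
23 | (4R,5R,7E,9E)-4-(benzyloxy)-10-ethoxy-7,8-dimethyl-5-(prop-1-en-2-yl)deca-1,7,9-trien-3-one | C=CC(=O)[C@H](OCc1ccccc1)[C@@H](C(C)=C)C/C(C)=C(C)/C=C/OCC | intermediate
24 | (2R,5S,7R,8R,10S)-8-(benzyloxy)-2-ethoxyeremophila-3,11-dien-9-one | C=C(C)[C@H]1C[C@@]2(C)[C@H](C[C@@H](OCC)C=C2C)C(=O)[C@@H]1OCc1ccccc1 | intermediate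
25 | (2R,5S,7R,8R,9S,10S)-8-(benzyloxy)-2-ethoxyeremophila-3,11-dien-9-ol | C=C(C)[C@H]1C[C@@]2(C)[C@H](C[C@@H](OCC)C=C2C)[C@H](O)[C@@H]1OCc1ccccc1 | intermediate
26 | water | O | starting material
27 | (5S,7R,8R,9S,10S)-8-(benzyloxy)-9-hydroxyeremophila-3,11-dien-2-one | C=C(C)[C@H]1C[C@@]2(C)[C@H](CC(=O)C=C2C)[C@H](O)[C@@H]1OCc1ccccc1 | intermediate
28 | (4S,5R,7R,8R,9S,10S)-8,9-dihydroxyeremophil-11-en-2-one | C=C(C)[C@H]1C[C@@]2(C)[C@H](CC(=O)C[C@@H]2C)[C@H](O)[C@@H]1O | intermediate
29 | (R)-2-methylbutanoic acid | CC[C@@H](C)C(=O)O | starting material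
30 | (4S,5R,7R,8R,9S,10S)-9-hydroxy-8-[(2R)-2-methylbutanoyloxy]eremophil-11-en-2-one | C=C(C)[C@H]1C[C@@]2(C)[C@H](CC(=O)C[C@@H]2C)[C@H](O)[C@@H]1OC(=O)[C@H](C)CC | intermediate
31 | tiglic acid | C/C=C(\C)C(=O)O | starting material
32 | tiglic 2,4,6-trichlorobenzoic anhydride | C/C=C(\C)C(=O)OC(=O)c1c(Cl)cc(Cl)cc1Cl | intermediate (not isolated)
33 | CNP0312791.1, (4S,5R,7R,8R,9S,10S)-8-[(2R)-2-methylbutanoyloxy]-9-[(2E)-2-methylbut-2-enoyloxy]eremophil-11-en-2-one | C=C(C)[C@H]1C[C@@]2(C)[C@H](CC(=O)C[C@@H]2C)[C@H](OC(=O)/C(C)=C/C)[C@@H]1OC(=O)[C@H](C)CC | target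

**Step count and risks**

Total step count: 16. Longest linear sequence: 14 steps (steps 1–6 and 9–16); the diene fragment adds steps 7 and 8.

Steps most likely to fail:

Step 11 (cycloaddition). The exo mode or attack on the other enone face may compete if chelation is incomplete. The Lewis acid may ionise or hydrolyse the enol ether, or a stepwise Michael-type closure may divert material to a bridged skeleton. The hindered diene terminus may also react too slowly.

Step 9 (Negishi coupling). Iodide 15 may close back to lactone 11 through attack of the amide oxygen on C6 during iodination or zinc insertion. Zinc insertion may stall, or transmetalation to the crowded alkenylpalladium intermediate may be slow. The fallback installs the amide after the coupling. Setting out from imide 9, the LiBH4 reduction is quenched cold at pH 7 and the crude hydroxy ester 10 is iodinated at once (I2, PPh3, imidazole). This should give ethyl (2R,3R)-2-(benzyloxy)-3-(iodomethyl)-4-methylpent-4-enoate F1, an ester-bearing iodide of the kind routinely turned into alkylzinc reagents. Zinc insertion should give [(2R,3R)-3-(benzyloxy)-4-ethoxy-4-oxo-2-(prop-1-en-2-yl)butyl]zinc iodide F2. The same palladium-catalysed coupling with 19 should then give ethyl (2R,3R,5E,7E)-2-(benzyloxy)-8-ethoxy-5,6-dimethyl-3-(prop-1-en-2-yl)octa-5,7-dienoate F3. Treatment with i-PrMgCl and N,O-dimethylhydroxylamine hydrochloride (THF, −20 °C) converts the ester into amide 21, where the route is rejoined.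

Step 8 (mono-coupling of the diiodide). Reductive loss of both iodine atoms from 17 under palladium and phosphine may regenerate but-2-yne, or a second coupling may occur at the remaining C–I bond. The fallback differentiates the two halogen positions. Setting out from but-2-yne 16, IBr (CH2Cl2, −78 °C) should add anti to give (E)-2-bromo-3-iodobut-2-ene F4. Suzuki–Miyaura coupling with 18 should then take place only at the C–I bond and give (1E,3E)-4-bromo-1-ethoxy-3-methylpenta-1,3-diene F5. Its C–Br bond is coupled with zinc reagent 20 under the Negishi conditions of step 9, and the route is rejoined at 21.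

**Further compounds**

F1 | step 9 | ethyl (2R,3R)-2-(benzyloxy)-3-(iodomethyl)-4-methylpent-4-enoate | CCOC(=O)[C@H](OCc1ccccc1)[C@@H](C(C)=C)CI
F2 | step 9 | [(2R,3R)-3-(benzyloxy)-4-ethoxy-4-oxo-2-(prop-1-en-2-yl)butyl]zinc iodide | CCOC(=O)[C@H](OCc1ccccc1)[C@@H](C(C)=C)C[Zn]I
F3 | step 9 | ethyl (2R,3R,5E,7E)-2-(benzyloxy)-8-ethoxy-5,6-dimethyl-3-(prop-1-en-2-yl)octa-5,7-dienoate | CCOC(=O)[C@H](OCc1ccccc1)[C@@H](C(C)=C)C/C(C)=C(C)/C=C/OCC
F4 | step 8 | (E)-2-bromo-3-iodobut-2-ene | Br/C(C)=C(C)/I
F5 | step 8 | (1E,3E)-4-bromo-1-ethoxy-3-methylpenta-1,3-diene | CCO/C=C/C(C)=C(C)/Br
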